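(The runs are simulated with made-up constants.)

Late in the summer flask the curve has gone nearly flat: from 150 min to 180 min you see product climb by 0.5 percentage points, against a scatter of 0.3 points, and 53.5% of the charge is still not showing as product.

| flask | substrate | free catalyst | temperature | remark | time |
|---|---|---|---|---|---|
| summer | 0.020 M | 2.6 mM | 20 °C | the very flask that is asked about, followed so far |  |
| spring | 0.020 M | 3.9 mM | 5 °C | run made earlier |  |
| flask | 0.020 M | 2.6 mM | 20 °C |  | 4.0 h |

| summer: time / min | summer: product / % | spring: time / min | spring: product / % |
|---|---|---|---|
| 15.0 | 8.4 | 8.00 | 0.5 |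
| 50.0 | 31.2 | 15.0 | 0.1 |
| 80.0 | 40.7 | 20.0 | 1.2 |
| 150 | 46.0 | 30.0 | 2.4 |
| 180 | 46.5 | 40.0 | 3.9 |

(readings scatter by 0.3 percentage points)

- ochre: at 4.0 h raise the temperature by 15 K, then wait 8.0 h
- grey: change nothing and wait 8.0 h more
- green: at 4.0 h add free catalyst, 100% of the amount charged, then wait 8.0 h
- violet: at 4.0 h add substrate, 50.0% of the amount charged, then wait 8.0 h

- what is added takes up no volume worth counting
- the analysis behind the earlier runs scatters by 0.3 percentage points, standard deviation
- a reading or a percentage of product counts all its forms, free or not

- product, in percent of the substrate first charged, at 4.0 h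
- the option that brings most further product ("none" if no option brings more than 2 percentage points) (ochre / grey / green / violet / none)
- product present, in percent of the substrate first charged, after ochre
- product present, in percent of the substrate first charged, after grey

Set the spring run beside it. It looks nearly the same, with the same substrate and 1.50 times the free catalyst, but it is colder. At 40.0 min the spring run shows 3.9%, and the summer run had more, 8.4%, already at 15.0 min. The spring readings stop at 40.0 min, against 180 min in the summer run, so the spring run shows no ceiling, and you read that from the summer run.

Treat the late curve as a gap closing exponentially at rate k. Take the last reading as the ceiling, get k from the gaps at 80.0 min and 150 min, add the tail still to come, and go round again with the new ceiling: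

first round: k = 0.0350 min⁻¹, ceiling 46.8%

second round: k = 0.0295 min⁻¹, ceiling 46.9%

at 4.0 h: 46.8%

The flat end by itself could be a balance or a dying catalyst (deactivation). Reckon with the dying catalyst: k is then its decay, and 0.0839% of it is left at 4.0 h. Grey then brings 0.10 points, less than 2 points.

Now define the reach, −ln(1 − c(product)∞/c(substrate) charged), which is the number of e-foldings a catalyst charge can drive before it dies, proportional to that charge:

reach = 0.632

Green puts a fresh dose, 100% of the first charge, on what remains, so it should bring 25 points, more than 2 points.

The forecast gives 46.9%, where this reckoning gave 46.8%, then 47% after grey and 47.1% after ochre, and picks green: “Fresh catalyst would restart conversion, so green is best”.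

    free catalyst + intermediate → free catalyst + product (k = 15.8 M⁻¹ min⁻¹, Ea = 64.0 kJ mol⁻¹)
    crystals ⇌ product, rate k2*(cs2 - [product]) while solid is left; crystals form when [product] > cs2 (solubility = 1.00 mM, k = 0.975 min⁻¹)
    free catalyst → spent catalyst (k = 0.0307 min⁻¹, Ea = 97.0 kJ mol⁻¹)
    substrate → intermediate (k = 0.0337 min⁻¹, Ea = 93.0 kJ mol⁻¹)
    (constants at 20 °C)

The flask gives 46.6%, 46.7% after grey, 46.6% after ochre, and green is best, bringing 39 points against the 25 points from the reach. Free catalyst has a half-life of 22.6 min, shorter than the 32 min of intermediate at 20.6 min, and at 24.0 min the flask holds 47.9% of its free catalyst with 44.5% of substrate not yet turned. Scaled to 0.0010 M of free catalyst, the reach gives 21.6%, and that flask holds 22.8%.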